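**Strategy**

Lignan numbering is used (phenol half C7–C8–C9, prenyl ether half C7'–C8'–C9'). The route rests on cutting ring B (C7'–O–C9–C8–C8') from ring A (C7–O–C9'–C8'–C8) at the cis-fused C8–C8' bond that both rings share. Forward, the three-atom unit C7'–O–C9 is delivered as an aryl carbonyl ylide and added suprafacially to the C8=C8' alkene of an (S)-γ-aryl butenolide whose carbonyl is C9'. One operation closes ring B, forms C7'–C8' and C8–C9 and sets C8, C8' and C7' from the single C7 stereocentre. The precursors are O-pivaloyl butenolide 7 and the prenyl-bearing α-chloro (trimethylsilyl)methyl ether 15; afterwards only C9' is deoxygenated.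

Key step: step 8

**Remarks on the chemistry**

- Configuration: the target is 7S,8R,7'S,8'R with both aryl groups exo on the cis-fused bicycle. (S)-7 has the same spatial arrangement at C7, and the anti, exo adduct 17 maps onto the target, so no structure needed correction.
- Precursor design: a prenyl ether does not tolerate anhydrous HCl (Markovnikov addition to the alkene, ether cleavage). Chloro ether 15 is therefore made from acetal 13 with acetyl chloride under aprotic conditions.
- Assumption: the sense of induction in step 2 is taken to follow that of zinc–ProPhenol alkynylations of other aldehydes. The (S,S)-ligand is therefore specified for Si-face attack; its enantiomer is used if a Mosher ester analysis of 5 shows the opposite sense.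

**Route**

Step 1
Reactants: 1 vanillin; 2 pivaloyl chloride
Product: 3 4-formyl-2-methoxyphenyl pivalate (O-pivaloylvanillin)
Conditions: Et3N, DMAP (cat.), CH2Cl2, 0 °C to rt
Reagents that add atoms: pivaloyl chloride (2), CC(C)(C)C(Cl)=O
Why: Amine/DMAP-mediated acylation of the phenol is fast and chemoselective, and the hindered pivalate withstands Me2Zn, hydrogenation and fluoride and is later removed by the same hydride that reduces the lactone.

Step 2
Reactants: 3 O-pivaloylvanillin; 4 methyl propiolate
Product: 5 methyl (R)-4-hydroxy-4-(3-methoxy-4-pivaloyloxyphenyl)but-2-ynoate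
Conditions: 4 (3 equiv), Me2Zn (3 equiv), (S,S)-ProPhenol (10 mol %), Ph3P=O (20 mol %), toluene, 4 °C; aq. NH4Cl
Reagents that add atoms: methyl propiolate (4), C#CC(=O)OC
Why: In this catalytic enantioselective alkynylation of an aldehyde (dinuclear zinc–ProPhenol), the zinc alkynylide formed from 4 and Me2Zn is delivered inside the chiral bimetallic pocket to the Si face of the aldehyde, which sets C7 (descriptor R here only because the alkynyl group outranks the aryl group), while both ester groups are inert to Me2Zn.

Step 3
Reactants: 5 hydroxy ynoate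
Product: 7 (S)-5-(3-methoxy-4-pivaloyloxyphenyl)furan-2(5H)-one, via Z-hydroxy enoate 6 (not isolated)
Conditions: H2 (1 atm), Pd/CaCO3 poisoned with Pb(OAc)2, quinoline, EtOAc, rt; then PPTS (cat.), CH2Cl2, rt
Reagents that add atoms: none
Why: Syn semihydrogenation of the alkyne on poisoned palladium gives the Z-enoate 6, whose C7 hydroxyl lies next to the ester and closes the butenolide by acid-catalysed lactonisation without touching the C7–O bond, so the configuration is retained and no base that could remove the acidic C7–H is present.

Step 4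
Reactants: 1 vanillin; 8 prenyl bromide
Product: 9 3-methoxy-4-(3-methylbut-2-en-1-yloxy)benzaldehyde (O-prenylvanillin)
Conditions: K2CO3, DMF, rt
Reagents that add atoms: prenyl bromide (8), CC(C)=CCBr
Why: In this Williamson ether synthesis the phenoxide displaces the primary allylic bromide by SN2, and no stereocentre is formed.

Step 5
Reactants: 10 (trimethylsilyl)methanol; 11 chlorotrimethylsilane
Product: 12 trimethyl[(trimethylsilyl)methoxy]silane
Conditions: Et3N, Et2O, 0 °C to rt; filtration, distillation
Reagents that add atoms: chlorotrimethylsilane (11), C[Si](C)(C)Cl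
Why: O-Silylation of the primary alcohol with a chlorosilane and an amine base gives the distillable silyl ether that allows acetalisation under aprotic conditions.

Step 6
Reactants: 9 O-prenylvanillin; 12 trimethyl[(trimethylsilyl)methoxy]silane
Product: 13 3-methoxy-4-prenyloxybenzaldehyde bis[(trimethylsilyl)methyl] acetal
Conditions: 12 (2.3 equiv), Me3SiOTf (3 mol %), CH2Cl2, −78 to −20 °C; pyridine quench
Reagents that add atoms: trimethyl[(trimethylsilyl)methoxy]silane (12), C[Si](C)(C)CO[Si](C)(C)C
Why: In this Noyori acetalisation Me3SiOTf activates the aldehyde for two successive additions of the alkoxysilane, formation of the Si–O–Si bond drives the reaction in the cold, and the prenyl ether never meets a protic acid (two identical alkoxy groups, so no stereocentre).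

Step 7
Reactants: 13 bis[(trimethylsilyl)methyl] acetal; 14 acetyl chloride
Product: 15 racemic α-chloro-(3-methoxy-4-prenyloxybenzyl) (trimethylsilyl)methyl ether
Conditions: 14 (1.05 equiv), ZnBr2 (0.5 mol %), CH2Cl2, 0 °C; volatiles removed in vacuo, crude used at once
Reagents that add atoms: acetyl chloride (14), CC(Cl)=O
Why: In this zinc-catalysed acetal–acyl chloride exchange one acetal oxygen is acylated, the ester leaves and chloride captures the aryl-stabilised oxocarbenium ion, which gives the α-chloro ether without free HCl; the new stereocentre is racemic and is erased in step 8.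

Step 8
Reactants: 7 (S)-butenolide; 15 α-chloro (trimethylsilyl)methyl ether
Product: 17 (3S,3aR,6S,6aS)-6-(3-methoxy-4-prenyloxyphenyl)-3-(3-methoxy-4-pivaloyloxyphenyl)tetrahydro-1H,3H-furo[3,4-c]furan-1-one (cis-fused 9'-oxo furofuran), via carbonyl ylide 16 (not isolated)
Conditions: 15 (2 equiv), CsF (dried, 3 equiv, added in portions), MeCN, 0 °C to rt
Reagents that add atoms: α-chloro (trimethylsilyl)methyl ether (15), C[Si](C)(C)COC(Cl)c1ccc(OCC=C(C)C)c(OC)c1
Why: Fluoride attacks silicon of 15 while chloride leaves (1,3-elimination through the aryl-stabilised oxocarbenium ion pair) and frees the planar ylide 16, a four-electron 1,3-dipole that adds in one concerted suprafacial step to the electron-poor C8=C8' bond of 7. The closest known reaction type is the (3+2) cycloaddition of non-stabilised carbonyl ylides, released by CsF from α-chloroalkyl (trimethylsilyl)methyl ethers, with acrylates, maleates and related acceptors. Ring B (C7'–O–C9–C8–C8') closes as a concerted five-membered cycloaddition in which C8–C9 and C8'–C7' form on the same face, so the A/B ring fusion can only be cis. C8 and C8' are set by the C7 aryl group, which shields one face of the flat butenolide so that the dipole enters anti to it (C9 trans to that aryl group), and C7' is set by the exo approach in which the ylide aryl group points away from the lactone ring (aryl trans to C9'). The regiochemistry follows from the donor aryl group holding the positive charge at C7', which leaves the largest HOMO coefficient on the small CH2 terminus for attack at the β-carbon C8, the carbon with the largest LUMO coefficient. The step needs this regiochemistry, anti and exo selectivity and retention of the C7 configuration; the first three rest on the single stereocentre and the polarisation of the two partners, and the last is protected by keeping fluoride the limiting species (portionwise CsF, excess 15, 0 °C) so that the acidic C7–H is not removed.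

Step 9
Reactants: 17 cycloadduct lactone
Product: 18 (3S,3aR,6S,6aS)-3-(4-hydroxy-3-methoxyphenyl)-6-(3-methoxy-4-prenyloxyphenyl)tetrahydro-1H,3H-furo[3,4-c]furan-1-ol (lactol, anomeric mixture at C9')
Conditions: iBu2AlH (4.5 equiv), CH2Cl2, −78 °C; MeOH, then aq. KNaC4H4O6 (potassium sodium tartrate)
Reagents that add atoms: none
Why: Partial hydride reduction of a γ-lactone to the lactol is reliable with iBu2AlH at −78 °C, and the excess reagent cleaves the aryl pivalate reductively in the same flask; C9' becomes an uncontrolled anomeric centre that step 10 removes, and no other stereocentre is touched.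

Step 10
Reactants: 18 lactol
Product: 20 4-[(1S,3aR,4S,6aR)-4-(3-methoxy-4-prenyloxyphenyl)tetrahydro-1H,3H-furo[3,4-c]furan-1-yl]-2-methoxyphenol (target), via oxocarbenium ion 19 (not isolated)
Conditions: Et3SiH (5 equiv), BF3·OEt2 (2.5 equiv), CH2Cl2, −78 °C; cold aq. NaHCO3
Reagents that add atoms: none
Why: In this ionic reduction of a lactol BF3·OEt2 ionises the anomeric hydroxyl to the cyclic oxocarbenium ion 19, which Et3SiH reduces at C9' to a CH2 group (no stereocentre), and at −78 °C the benzylic C7–O and C7'–O bonds and the prenyl ether should not ionise, so the four stereocentres are kept.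

**Compound list**

1 | vanillin | COc1cc(C=O)ccc1O | starting material
2 | pivaloyl chloride | CC(C)(C)C(Cl)=O | starting material
3 | 4-formyl-2-methoxyphenyl pivalate | CC(C)(C)C(=O)Oc1ccc(C=O)cc1OC | intermediate
4 | methyl propiolate | C#CC(=O)OC | starting material
5 | methyl (R)-4-hydroxy-4-(3-methoxy-4-pivaloyloxyphenyl)but-2-ynoate | CC(C)(C)C(=O)Oc1ccc(cc1OC)[C@@H](O)C#CC(=O)OC | intermediate
6 | methyl (2Z,4S)-4-hydroxy-4-(3-methoxy-4-pivaloyloxyphenyl)but-2-enoate | CC(C)(C)C(=O)Oc1ccc(cc1OC)[C@@H](O)/C=C\C(=O)OC | intermediate (not isolated)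
7 | (S)-5-(3-methoxy-4-pivaloyloxyphenyl)furan-2(5H)-one | CC(C)(C)C(=O)Oc1ccc(cc1OC)[C@H]2OC(=O)C=C2 | intermediate
8 | prenyl bromide | CC(C)=CCBr | starting material
9 | 3-methoxy-4-(3-methylbut-2-en-1-yloxy)benzaldehyde | COc1cc(C=O)ccc1OCC=C(C)C | intermediate
10 | (trimethylsilyl)methanol | C[Si](C)(C)CO | starting material
11 | chlorotrimethylsilane | C[Si](C)(C)Cl | starting material
12 | trimethyl[(trimethylsilyl)methoxy]silane | C[Si](C)(C)CO[Si](C)(C)C | intermediate
13 | 3-methoxy-4-prenyloxybenzaldehyde bis[(trimethylsilyl)methyl] acetal | C[Si](C)(C)COC(OC[Si](C)(C)C)c1ccc(OCC=C(C)C)c(OC)c1 | intermediate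
14 | acetyl chloride | CC(Cl)=O | starting material
15 | racemic α-chloro-(3-methoxy-4-prenyloxybenzyl) (trimethylsilyl)methyl ether | C[Si](C)(C)COC(Cl)c1ccc(OCC=C(C)C)c(OC)c1 | intermediate
16 | carbonyl ylide ArCH=O(+)–CH2(−), Ar = 3-methoxy-4-prenyloxyphenyl | [CH2-][O+]=Cc1ccc(OCC=C(C)C)c(OC)c1 | intermediate (not isolated)
17 | (3S,3aR,6S,6aS)-6-(3-methoxy-4-prenyloxyphenyl)-3-(3-methoxy-4-pivaloyloxyphenyl)tetrahydro-1H,3H-furo[3,4-c]furan-1-one; cis-fused, both aryl groups exo | CC(C)(C)C(=O)Oc1ccc(cc1OC)[C@H]2OC(=O)[C@H]3[C@@H]2CO[C@@H]3c4ccc(OCC=C(C)C)c(OC)c4 | intermediate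
18 | (3S,3aR,6S,6aS)-3-(4-hydroxy-3-methoxyphenyl)-6-(3-methoxy-4-prenyloxyphenyl)tetrahydro-1H,3H-furo[3,4-c]furan-1-ol; lactol, both anomers at C9' | COc1cc([C@H]2OC(O)[C@H]3[C@@H]2CO[C@@H]3c2ccc(OCC=C(C)C)c(OC)c2)ccc1O | intermediate
19 | cyclic oxocarbenium ion at C9' derived from 18 | COc1cc([C@H]2[O+]=C[C@H]3[C@@H]2CO[C@@H]3c2ccc(OCC=C(C)C)c(OC)c2)ccc1O | intermediate (not isolated)
20 | 4-[(1S,3aR,4S,6aR)-4-(3-methoxy-4-prenyloxyphenyl)tetrahydro-1H,3H-furo[3,4-c]furan-1-yl]-2-methoxyphenol (7S,8R,7'S,8'R) | COc1cc([C@H]2OC[C@H]3[C@@H]2CO[C@@H]3c2ccc(OCC=C(C)C)c(OC)c2)ccc1O | target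

**Step count**

Total: 10 steps. Longest linear sequence: 6 steps (for example 1 → 3 → 5 → 7 → 17 → 18 → 20).

**Steps most likely to fail, with fallbacks**

Step 8. The cycloaddition may give the other regioisomer, poor anti or exo selectivity, or loss of enantiomeric purity through deprotonation of 7 at C7 by fluoride or by the ylide. The fallback builds ring B in two bond-forming stages, sets out from 7 (and uses 9) and returns at 17. Benzophenone-sensitised photoaddition of methanol to 7 (MeOH, Ph2CO, 350 nm) adds a hydroxymethyl radical to C8 anti to the C7 aryl group and gives (4R,5S)-4-(hydroxymethyl)-5-(3-methoxy-4-pivaloyloxyphenyl)dihydrofuran-2(3H)-one F1. Aldehyde 9 is converted with HC(OMe)3 and catalytic PPTS into its dimethyl acetal F2. Acid-catalysed acetal exchange between F1 and F2 (PPTS, toluene, removal of MeOH) gives the mixed methyl acetal F3. Me3SiOTf and Et3N in CH2Cl2 at −78 °C then enolise the lactone as its silyl enol derivative and ionise the acetal in the same flask. The tethered oxocarbenium carbon C7' is attacked by C8' (intramolecular Mukaiyama-type addition), which can only give the cis-fused bicycle and should place the aryl group exo, giving 17. The tether fixes the regiochemistry and the butenolide never meets a base.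

Step 10. The Lewis acid may ionise the prenyl ether or a benzylic C–O bond, which would mean loss of the prenyl group or epimerisation at C7 or C7'. The fallback removes the carbonyl oxygen without acid, sets out from 17, replaces steps 9 and 10 and returns at 20. Lawesson's reagent in toluene at 100 °C converts 17 into the thionolactone F4. Ph3SnH with AIBN in refluxing toluene replaces sulfur by two hydrogens through radical desulfurisation and gives the O-pivaloyl furofuran F5. NaOMe in MeOH then removes the pivalate and gives 20.

Step 2. The alkynylation may give insufficient enantioselectivity or the opposite facial sense. The fallback secures C7 by enzymatic resolution, sets out from 3 and returns at 7. CH2=CHMgBr in THF at −78 °C adds to 3 and gives racemic 1-(3-methoxy-4-pivaloyloxyphenyl)prop-2-en-1-ol F6. Novozym 435 (immobilised Candida antarctica lipase B) with vinyl acetate in tert-butyl methyl ether acetylates the (R)-enantiomer and leaves the (S)-alcohol F7, which is separated from the acetate. Acryloyl chloride and iPr2NEt in CH2Cl2 at 0 °C give the (S)-acrylate F8. Ring-closing metathesis with the second-generation Grubbs catalyst in CH2Cl2 at 40 °C closes the butenolide and gives 7.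

**Further compounds**

F1 | step 8 | (4R,5S)-4-(hydroxymethyl)-5-(3-methoxy-4-pivaloyloxyphenyl)dihydrofuran-2(3H)-one | CC(C)(C)C(=O)Oc1ccc(cc1OC)[C@H]2OC(=O)C[C@@H]2CO
F2 | step 8 | 3-methoxy-4-prenyloxybenzaldehyde dimethyl acetal | COC(OC)c1ccc(OCC=C(C)C)c(OC)c1
F3 | step 8 | mixed methyl acetal of F1 with 3-methoxy-4-prenyloxybenzaldehyde (both epimers at the acetal carbon) | CC(C)(C)C(=O)Oc1ccc(cc1OC)[C@H]2OC(=O)C[C@@H]2COC(OC)c3ccc(OCC=C(C)C)c(OC)c3
F4 | step 10 | thionolactone of 17 (C9'=S) | CC(C)(C)C(=O)Oc1ccc(cc1OC)[C@H]2OC(=S)[C@H]3[C@@H]2CO[C@@H]3c4ccc(OCC=C(C)C)c(OC)c4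
F5 | step 10 | O-pivalate of the target | CC(C)(C)C(=O)Oc1ccc(cc1OC)[C@H]2OC[C@H]3[C@@H]2CO[C@@H]3c4ccc(OCC=C(C)C)c(OC)c4
F6 | step 2 | racemic 1-(3-methoxy-4-pivaloyloxyphenyl)prop-2-en-1-ol | CC(C)(C)C(=O)Oc1ccc(cc1OC)C(O)C=C
F7 | step 2 | (S)-1-(3-methoxy-4-pivaloyloxyphenyl)prop-2-en-1-ol | CC(C)(C)C(=O)Oc1ccc(cc1OC)[C@@H](O)C=C
F8 | step 2 | (S)-1-(3-methoxy-4-pivaloyloxyphenyl)allyl acrylate | CC(C)(C)C(=O)Oc1ccc(cc1OC)[C@@H](OC(=O)C=C)C=C
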